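1. The ratio r of protic impurity to starting material in the charge of the flask, followed so far as elm, is 0.500. The runs and the questions are these:

| setting | elm | cedar | flask |
|---|---|---|---|
| starting material | 0.010 M | 0.010 M | 0.010 M |
| reagent | 0.025 M | 0.025 M | 0.0250 M |
| protic impurity | 5 mM | 5 mM | 5.00 mM |
| catalyst | 50 µM | 50 µM | 50 µM |
| temperature | 90 °C | 85 °C | 90 °C |
| remark | the very flask that is asked about, followed so far | run made earlier |  |
| time |  |  | 8.0 d |

| run | time / d | target / % |
|---|---|---|
| elm | 0.833 | 38 |
| elm | 1.67 | 49 |
| elm | 3.00 | 50 |
| elm | 4.00 | 48 |
| elm | 5.00 | 50 |
| elm | 6.00 | 48 |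
| cedar | 0.833 | 34 |
| cedar | 1.67 | 42 |
| cedar | 3.00 | 48 |
| cedar | 4.00 | 46 |
| cedar | 5.00 | 51 |
| cedar | 6.00 | 50 |

(readings scatter by 2 percentage points)

- zeta: at 8.0 d add reagent, 50.0 % of the amount charged, then wait 2.5 d
- beta: at 8.0 d raise the temperature by 10 K, then wait 2.5 d
- eta: at 8.0 d take out 90 % of the target then present, then wait 2.5 d
- gamma: at 8.0 d add catalyst, 50.0 % of the amount charged, then wait 2.5 d
- alpha: change nothing and wait 2.5 d more

- target, in percent of the starting material first charged, at 8.0 d
- what to do for the largest gain in target; "none" if nothing gains more than 2 percentage points (zeta / beta / eta / gamma / alpha / none)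
- target present, with what was taken out counted in, in percent of the starting material first charged, after eta
- target present, with what was taken out counted in, in percent of the starting material first charged, after gamma

- target that was removed still counts
- additions bring no volume worth counting

2. Follow one molecule of starting material, and suppose that one molecule of impurity destroys one molecule of it. At its fork the molecule either goes by the catalyst towards target or meets the impurity and is lost to target.

3. In the first extreme the catalyst takes the molecule each time, and target reaches 100 %.

4. In the second extreme the impurity takes the molecule each time until its charge is used, as limiting reagent of the loss. Target is then the floor yield Y_f, the charge minus r, or 50.0 %.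

5. On this supposition the impurity can claim a share r and no more, so the real flask lies between these. From 3.00 d on, elm reads 49.0 % on average and cedar 48.8 %, with a scatter of 2 percentage points per reading. Within that scatter these averages lie about at the floor, for elm and for cedar.

6. The reckoning made here commits to 50.0 % for the flask at 8.0 d. The average of elm and the share r together leave 1.00 % of the starting material unaccounted for, a figure that carries the scatter of the readings. So this reckoning names none as best, expecting no option to gain more than 2 points, and it expects 50.0 % after eta and after gamma.

7. The forecast gives 49 % at 8.0 d, gamma as best, 49 % after eta and 64 % after gamma, holding that “the reaction stops with the catalyst dead”. It parts from the reckoning above at gamma.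

8. The flask gives 50.0 %, best none, 50.0 % after eta and 50.0 % after gamma.

    starting material + protic impurity → quenched substrate (k = 150 M⁻¹ h⁻¹, Ea = 77.0 kJ mol⁻¹)
    starting material + catalyst ⇌ catalyst + intermediate (K = 1.70, k = 2700 M⁻¹ h⁻¹, Ea = 49.0 kJ mol⁻¹, ΔH = 41.0 kJ mol⁻¹)
    reagent + catalyst + intermediate → catalyst + target (k = 1.50 × 10⁵ M⁻² h⁻¹, Ea = 54.0 kJ mol⁻¹)
    (constants at 90 °C)

9. In the flask, the path from starting material and protic impurity to quenched substrate has half of its turnover behind it by 0.564 h, much earlier than the path to target at 0.476 d, and at 8.00 d the impurity stands at 0.028 % of its charge, the catalyst at 100 % live, and the target at Y_f, 50.0 %. In the neighbour flask with 2.0 × 10⁻⁴ M of catalyst, 10 % of the impurity remains at 8.00 d, Y_f plus r times that share comes to 55.0 %, and the target stands at 55.2 %.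

(The numbers in the tables were generated by integration for substances that don't exist, and the scatter is random.)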